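The dihydrofuran ring is opened across O1–C7a and C2–C3 (benzofuran numbering; C9 is the carbon on C3). This leaves an aryl aldehyde, whose C=O becomes C2–O1, and a ring B arylacetate in which C3 is enolizable (alpha to the C9 ester) and C7a carries fluorine para to the C5 acrylate. One flask joins them in a [3+2] sense: a reagent-controlled boron aldol forms C2–C3 and fixes C2, then the freed alkoxide O1 closes onto C7a by SNAr. The acrylate that activates C7a is later reduced, together with the C9 ester, to the two primary alcohols, which are acylated and desilylated.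

Key step: step 5

Remark: Ipc2BOTf (available in either hand from α-pinene) is used as the antipode that gives (S) at C2; acid 1 is taken to be a catalogue compound.

Step 1
Reactants: 1 2-(2-fluoro-3-methoxyphenyl)acetic acid
Product: 2 methyl 2-(2-fluoro-3-methoxyphenyl)acetate
Conditions: MeOH, H2SO4 (cat.), reflux
Reagents that add atoms: methanol, CO
Why: Fischer esterification driven by excess methanol; the methyl ester matches the methoxide used in step 5, so ester exchange there is silent.

Step 2
Reactants: 2 methyl 2-(2-fluoro-3-methoxyphenyl)acetate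
Product: 4 methyl 2-(5-bromo-2-fluoro-3-methoxyphenyl)acetate, via aryl boronate 3 (not isolated)
Conditions: [Ir(OMe)(cod)]2 (cat.), 4,4'-di-tert-butyl-2,2'-bipyridine, B2pin2, THF, 80 °C; evaporate; CuBr2, MeOH–H2O, 80 °C
Reagents that add atoms: copper dibromide, [Cu+2].[Br-].[Br-] (bromine of 4); bis(pinacolato)diboron, CC1(C)OB(OC1(C)C)B1OC(C)(C)C(C)(C)O1 (boryl group of 3 only)
Why: Sterically controlled iridium-catalysed arene C–H borylation should go to C5, the only ring C–H of this 1,2,3-trisubstituted arene without an ortho substituent, and copper-mediated bromodeboronation in the same flask should give the bromide para to fluorine.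

Step 3
Reactants: 4 methyl 2-(5-bromo-2-fluoro-3-methoxyphenyl)acetate; 5 methyl acrylate
Product: 6 methyl (E)-3-[4-fluoro-3-methoxy-5-(2-methoxy-2-oxoethyl)phenyl]prop-2-enoate
Conditions: Pd(OAc)2 (cat.), P(o-tol)3, Et3N, DMF, 100 °C
Reagents that add atoms: none
Why: Mizoroki–Heck reaction of an unhindered aryl bromide with an acrylate; syn insertion and syn beta-hydride elimination should give the E alkene.

Step 4
Reactants: 7 syringaldehyde (4-hydroxy-3,5-dimethoxybenzaldehyde)
Product: 8 3,5-dimethoxy-4-(triisopropylsilyloxy)benzaldehyde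
Conditions: i-Pr3SiCl, imidazole, DMF, 40 °C
Reagents that add atoms: chlorotriisopropylsilane, CC(C)[Si](Cl)(C(C)C)C(C)C
Why: Silylation of the acidic phenol; the bulky silyl ether between two methoxy groups should survive the boron triflate, methoxide and hydride steps and leave with fluoride at the end.

Step 5
Reactants: 6 methyl (E)-3-[4-fluoro-3-methoxy-5-(2-methoxy-2-oxoethyl)phenyl]prop-2-enoate; 8 3,5-dimethoxy-4-(triisopropylsilyloxy)benzaldehyde
Product: 13 methyl (2S,3S)-2-[3,5-dimethoxy-4-(triisopropylsilyloxy)phenyl]-7-methoxy-5-[(E)-3-methoxy-3-oxoprop-1-enyl]-2,3-dihydro-1-benzofuran-3-carboxylate (2,3-trans), via boron enolate 9 (not isolated), via boron aldolate 10 (not isolated), via potassium alkoxide 11 (not isolated), via cis ester 12 (not isolated)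
Conditions: Ipc2BOTf (enantiomer chosen for (S) at C2), i-Pr2NEt, CH2Cl2, −78 °C; 8, −78 °C; then KOMe, THF–DMF, −40 to 0 °C; AcOH
Reagents that add atoms: none
Why: Amine-assisted enolboration of the only enolizable ester of 6 should give the E(O) boron enolate 9, which adds to 8 through a closed chair (Zimmerman–Traxler) transition state to the anti aldolate 10 (C2–C3 bond); methoxide then takes the boron as a borate, and the potassium alkoxide 11 adds to C7a, para to the acrylate, and expels fluoride through a Meisenheimer adduct (O1–C7a bond). The closest known reaction types are the reagent-controlled diisopinocampheylboron aldol of methyl arylacetates and the intramolecular SNAr etherification of 2-fluoroaryl alkoxides, here run as an aldol–SNAr annulation. The ring closes by 5-exo-trig attack of O1 on the arene carbon C7a. C2 is set by the isopinocampheyl groups on boron, which choose the aldehyde face, and is kept because the O1–C2 bond is not touched again; C3 is first set anti by the chair and is then equilibrated by methoxide through the ester enolate from cis ester 12 to the more stable trans ester 13. The step needs ring closure to be faster than retro-aldol of 11, which the five-membered intramolecular attack on an acrylate-activated C–F carbon at low temperature should secure. It also needs enolization at one site only, which holds because the cinnamate ester has no alpha hydrogen and all esters are methyl esters.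

Step 6
Reactants: 13 methyl (2S,3S)-2-[3,5-dimethoxy-4-(triisopropylsilyloxy)phenyl]-7-methoxy-5-[(E)-3-methoxy-3-oxoprop-1-enyl]-2,3-dihydro-1-benzofuran-3-carboxylate
Product: 14 (E)-3-[(2S,3R)-2-[3,5-dimethoxy-4-(triisopropylsilyloxy)phenyl]-3-(hydroxymethyl)-7-methoxy-2,3-dihydro-1-benzofuran-5-yl]prop-2-en-1-ol
Conditions: i-Bu2AlH, CH2Cl2, −78 to 0 °C; aq. KNaC4H4O6
Reagents that add atoms: none
Why: Hydride reduction of both methyl esters, 1,2-selective at the cinnamate, should give the diol without touching C2, the aryl silyl ether or the alkene; the C3 descriptor changes from S to R only because the priority of C9 falls.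

Step 7
Reactants: 14 (E)-3-[(2S,3R)-2-[3,5-dimethoxy-4-(triisopropylsilyloxy)phenyl]-3-(hydroxymethyl)-7-methoxy-2,3-dihydro-1-benzofuran-5-yl]prop-2-en-1-ol; 15 4-(tert-butyldimethylsilyloxy)benzoic acid (two equivalents)
Product: 16 [(2S,3R)-5-[(E)-3-[4-(tert-butyldimethylsilyloxy)benzoyloxy]prop-1-enyl]-2-[3,5-dimethoxy-4-(triisopropylsilyloxy)phenyl]-7-methoxy-2,3-dihydro-1-benzofuran-3-yl]methyl 4-(tert-butyldimethylsilyloxy)benzoate
Conditions: DCC, DMAP (cat.), CH2Cl2, 0 °C to rt
Reagents that add atoms: none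
Why: Steglich esterification of the two primary alcohols (one allylic) under neutral conditions that leave the silyl ethers and the allylic system alone.

Step 8
Reactants: 16 the tris-silyl bis-ester of step 7
Product: 17 quiquesetinerviusin B, [(2S,3R)-2-(4-hydroxy-3,5-dimethoxyphenyl)-5-[(E)-3-(4-hydroxybenzoyloxy)prop-1-enyl]-7-methoxy-2,3-dihydro-1-benzofuran-3-yl]methyl 4-hydroxybenzoate
Conditions: Bu4NF, AcOH, THF, 0 °C to rt
Reagents that add atoms: none
Why: Fluoride cleavage of the three aryl silyl ethers; the acetic acid buffer should keep the phenols protonated, so that the benzoates and the 2-aryl-dihydrofuran are not attacked.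

Compound list
1 | 2-(2-fluoro-3-methoxyphenyl)acetic acid | OC(=O)Cc1cccc(OC)c1F | starting material
2 | methyl 2-(2-fluoro-3-methoxyphenyl)acetate | COC(=O)Cc1cccc(OC)c1F | intermediate
3 | methyl 2-[2-fluoro-3-methoxy-5-(4,4,5,5-tetramethyl-1,3,2-dioxaborolan-2-yl)phenyl]acetate | COC(=O)Cc1cc(B2OC(C)(C)C(C)(C)O2)cc(OC)c1F | intermediate
4 | methyl 2-(5-bromo-2-fluoro-3-methoxyphenyl)acetate | COC(=O)Cc1cc(Br)cc(OC)c1F | intermediate
5 | methyl acrylate | C=CC(=O)OC | starting material
6 | methyl (E)-3-[4-fluoro-3-methoxy-5-(2-methoxy-2-oxoethyl)phenyl]prop-2-enoate | COC(=O)/C=C/c1cc(CC(=O)OC)c(F)c(OC)c1 | intermediate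
7 | syringaldehyde (4-hydroxy-3,5-dimethoxybenzaldehyde) | COc1cc(C=O)cc(OC)c1O | starting material
8 | 3,5-dimethoxy-4-(triisopropylsilyloxy)benzaldehyde | COc1cc(C=O)cc(OC)c1O[Si](C(C)C)(C(C)C)C(C)C | intermediate
9 | E(O) boron enolate of 6: methyl (E)-3-[3-[(Z)-2-[bis(isopinocampheyl)boryloxy]-2-methoxyethenyl]-4-fluoro-5-methoxyphenyl]prop-2-enoate (hand of the Ipc groups not drawn here or in 10) | COC(=O)/C=C/c1cc(OC)c(F)c(/C=C(\OC)OB(C2CC3CC(C3(C)C)C2C)C2CC3CC(C3(C)C)C2C)c1 | intermediate
10 | anti boron aldolate: methyl (2R,3S)-3-[bis(isopinocampheyl)boryloxy]-2-[2-fluoro-3-methoxy-5-[(E)-3-methoxy-3-oxoprop-1-enyl]phenyl]-3-[3,5-dimethoxy-4-(triisopropylsilyloxy)phenyl]propanoate | COC(=O)[C@H](c1cc(/C=C/C(=O)OC)cc(OC)c1F)[C@H](OB(C2CC3CC(C3(C)C)C2C)C2CC3CC(C3(C)C)C2C)c1cc(OC)c(O[Si](C(C)C)(C(C)C)C(C)C)c(OC)c1 | intermediate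
11 | potassium (1S,2R)-2-[2-fluoro-3-methoxy-5-[(E)-3-methoxy-3-oxoprop-1-enyl]phenyl]-3-methoxy-3-oxo-1-[3,5-dimethoxy-4-(triisopropylsilyloxy)phenyl]propan-1-olate | COC(=O)[C@H](c1cc(/C=C/C(=O)OC)cc(OC)c1F)[C@H]([O-])c1cc(OC)c(O[Si](C(C)C)(C(C)C)C(C)C)c(OC)c1.[K+] | intermediate
12 | methyl (2S,3R)-2-[3,5-dimethoxy-4-(triisopropylsilyloxy)phenyl]-7-methoxy-5-[(E)-3-methoxy-3-oxoprop-1-enyl]-2,3-dihydro-1-benzofuran-3-carboxylate (2,3-cis) | COc1cc([C@H]2Oc3c(OC)cc(/C=C/C(=O)OC)cc3[C@H]2C(=O)OC)cc(OC)c1O[Si](C(C)C)(C(C)C)C(C)C | intermediate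
13 | methyl (2S,3S)-2-[3,5-dimethoxy-4-(triisopropylsilyloxy)phenyl]-7-methoxy-5-[(E)-3-methoxy-3-oxoprop-1-enyl]-2,3-dihydro-1-benzofuran-3-carboxylate (2,3-trans) | COc1cc([C@H]2Oc3c(OC)cc(/C=C/C(=O)OC)cc3[C@@H]2C(=O)OC)cc(OC)c1O[Si](C(C)C)(C(C)C)C(C)C | intermediate
14 | (E)-3-[(2S,3R)-2-[3,5-dimethoxy-4-(triisopropylsilyloxy)phenyl]-3-(hydroxymethyl)-7-methoxy-2,3-dihydro-1-benzofuran-5-yl]prop-2-en-1-ol | COc1cc([C@H]2Oc3c(OC)cc(/C=C/CO)cc3[C@@H]2CO)cc(OC)c1O[Si](C(C)C)(C(C)C)C(C)C | intermediate
15 | 4-(tert-butyldimethylsilyloxy)benzoic acid | CC(C)(C)[Si](C)(C)Oc1ccc(cc1)C(=O)O | starting material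
16 | [(2S,3R)-5-[(E)-3-[4-(tert-butyldimethylsilyloxy)benzoyloxy]prop-1-enyl]-2-[3,5-dimethoxy-4-(triisopropylsilyloxy)phenyl]-7-methoxy-2,3-dihydro-1-benzofuran-3-yl]methyl 4-(tert-butyldimethylsilyloxy)benzoate | COc1cc([C@H]2Oc3c(OC)cc(/C=C/COC(=O)c4ccc(O[Si](C)(C)C(C)(C)C)cc4)cc3[C@@H]2COC(=O)c2ccc(O[Si](C)(C)C(C)(C)C)cc2)cc(OC)c1O[Si](C(C)C)(C(C)C)C(C)C | intermediate
17 | quiquesetinerviusin B, [(2S,3R)-2-(4-hydroxy-3,5-dimethoxyphenyl)-5-[(E)-3-(4-hydroxybenzoyloxy)prop-1-enyl]-7-methoxy-2,3-dihydro-1-benzofuran-3-yl]methyl 4-hydroxybenzoate | COc1cc([C@H]2Oc3c(OC)cc(/C=C/COC(=O)c4ccc(O)cc4)cc3[C@@H]2COC(=O)c2ccc(O)cc2)cc(OC)c1O | target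

Total step count: 8. Longest linear sequence: 7 steps (steps 1, 2, 3, 5, 6, 7, 8 from acid 1); step 4 is a one-step side branch.

Steps most likely to fail

Step 5. The potassium aldolate may revert to enolate and aldehyde (retro-aldol) before the ring closes, which would erode the configuration fixed at C2. The fallback sets out from 6 and 8. The same boron aldol is worked up with pH 7 buffer, MeOH and H2O2, and the anti aldol methyl (2R,3S)-2-[2-fluoro-3-methoxy-5-[(E)-3-methoxy-3-oxoprop-1-enyl]phenyl]-3-hydroxy-3-[3,5-dimethoxy-4-(triisopropylsilyloxy)phenyl]propanoate F1 is isolated. F1 is then converted with KN(SiMe3)2 (2.2 equivalents) in THF at −78 °C into the ester enolate–alkoxide dianion, the species of the Fráter–Seebach alkylation, which has no retro-aldol or dehydration path. DMF is added and the mixture is warmed until O1 has displaced fluoride. Quenching with MeOH and equilibration at C3 with NaOMe in MeOH should bring the route back at 13.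

Step 8. During the triple desilylation, phenoxide or fluoride may transfer or cleave the benzoate groups, and the free 4-hydroxyaryl group at C2 may open the dihydrofuran through a quinone methide under basic conditions. The fallback sets out from 14, which holds no ester. Its single silyl ether is removed with Bu4NF and AcOH to give (E)-3-[(2S,3R)-2-(4-hydroxy-3,5-dimethoxyphenyl)-3-(hydroxymethyl)-7-methoxy-2,3-dihydro-1-benzofuran-5-yl]prop-2-en-1-ol F2. Both primary alcohols of F2 are then esterified with unprotected 4-hydroxybenzoic acid under Mitsunobu conditions (PPh3, DIAD, THF, 0 °C), where the carboxylic acid is by far the more acidic partner and the phenols should stay free. This comes back at 17 without a final deprotection.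

Step 2. In the hot aqueous copper bromide stage the methyl ester may be hydrolysed or the boron lost by protodeboronation before bromine is installed. The fallback sets out from 2. The aryl boronate 3 is isolated after the borylation and coupled directly with methyl acrylate 5 in an oxidative Heck reaction (Pd(OAc)2, 2,9-dimethyl-1,10-phenanthroline, O2, DMF, 50 °C). This comes back at 6, leaves out bromide 4 and makes no compound outside the list (F0).

Further compounds
F1 | step 5 | methyl (2R,3S)-2-[2-fluoro-3-methoxy-5-[(E)-3-methoxy-3-oxoprop-1-enyl]phenyl]-3-hydroxy-3-[3,5-dimethoxy-4-(triisopropylsilyloxy)phenyl]propanoate | COC(=O)[C@H](c1cc(/C=C/C(=O)OC)cc(OC)c1F)[C@H](O)c1cc(OC)c(O[Si](C(C)C)(C(C)C)C(C)C)c(OC)c1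
F2 | step 8 | (E)-3-[(2S,3R)-2-(4-hydroxy-3,5-dimethoxyphenyl)-3-(hydroxymethyl)-7-methoxy-2,3-dihydro-1-benzofuran-5-yl]prop-2-en-1-ol | COc1cc([C@H]2Oc3c(OC)cc(/C=C/CO)cc3[C@@H]2CO)cc(OC)c1O
F0 | step 2 | none | none
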